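# Synthesis plan for CNP0273650.2 (compound 23) by an intramolecular Buchner ring expansion

## The problem

Target 23 is a daucane-type hydroazulene: a cyclopentane (C1–C5) trans-fused through C1–C5 to a cycloheptene (C1, C5–C10). C1 is the quaternary methyl-bearing carbon, C4 the tertiary carbinol carrying isopropyl, C5 the ring-fusion CH, C6 the CH–O–(4-hydroxybenzoyl) carbon, C7 a CH2, C8(CH3)=C9 the ring alkene and C10 the CH–O–angeloyl carbon. Five stereocentres, (1S,4R,5S,6S,10R), must be set: H5, the isopropyl group and both ester oxygens lie on one face, the C1 methyl and the C4 hydroxyl on the other. The centres can relay: C5 can steer a nucleophile at C4, the C4 hydroxyl can deliver a carbon to C1 and so fix the trans fusion, and the axial C1 methyl can shield one face of the seven-membered ring at C6. C10 has no neighbour placed to control it and needs a reagent. The fragile groups are the angelate (Z to E isomerisation to the tiglate), the allylic neopentyl C10 ester, the unprotectable tertiary alcohol and the free phenol; any intermediate with H5 next to a carbonyl is configurationally labile. The enabling feature is that ring atoms C6–C7–C8(CH3)=C9–C10(O)–C1 carry exactly the pattern of a benzene ring with oxygen ortho and methyl para to the carbon (C1) bearing the C2–C3–C4 chain. C5, the one ring atom missing from that arene, is bonded to C1 and C6 and is α to C4, so it can enter as the carbene carbon of a diazoketone and close both rings at once.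

## Retrosynthesis

**Esters and phenol (23 ⇐ 22 ⇐ 19 + 20; 19 ⇐ 18 ⇐ 16 + 17).** The two acyl C–O bonds and the phenol O–Si bond are cut first. The angelate goes on last, from alcohol 19 and angelic acid 20, so that the isomerisable Z-alkene meets only a buffered desilylation. The aroyl group (acid 17) goes on at C6 of hydroxy enone 16 while C10 is still a ketone (18), so two secondary hydroxyls never have to be told apart. The C10 carbinol is traced to the enone carbonyl of 18. The forward reduction has to be reagent-controlled.

**C6–O and C7–H (16 ⇐ 15 ⇐ 14).** The C6 hydroxyl and the C7 methylene are traced to a γ,δ-epoxide 15 of dienone 14. Direct hydration or 1,6-addition of an oxygen nucleophile offers no regiocontrol or facial control. In 14 the conjugation deactivates C8=C9 and leaves C6=C7 as the alkene a peracid attacks, with the C1 methyl shielding one face. Palladium/formate hydrogenolysis then removes only the allylic C7–O bond and keeps the enone conjugated.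

**C1–CH3 (14 ⇐ 13 ⇐ 12 ⇐ 11).** The C1 methyl and the C10 carbonyl together are a ring-opened cyclopropanol 13, hence a siloxycyclopropane 12 made by cyclopropanating the enol ether C1=C10 of triene 11. The C4 hydroxyl of 11 sits on the face where the methyl is needed, so a directed Simmons–Smith reaction sets the quaternary centre and the trans fusion without an enolate alkylation of uncertain facial outcome. A silyl enol ether is chosen over a methyl one. An alkoxycyclopropane carrying the C9=C8–C7=C6 diene would, under the acid a methyl ether needs, be protonated on the diene and ring-expand to a cyclobutanone. A silyl ether is removed by fluoride and the cyclopropanol opens under base at the C10–CH2 bond.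

**C4–isopropyl (11 ⇐ 10).** The C4–C(isopropyl) bond is cut to ketone 10. With H5 on one side and the C5–C6 bond on the other, the nucleophile enters syn to H5, giving the required C4 configuration. The reagent must not deprotonate the acidic C5–H.

**Both rings (10 ⇐ 9 ⇐ 8).** Bonds C5–C1 and C5–C6 are cut together. Trienone 10 is the valence tautomer of norcaradiene 9, which is the intramolecular carbene adduct of diazoketone 8. No neighbouring cut closes both rings and places the C10 oxygen, the C8 methyl and three alkenes in one operation from a flat arene with no stereocentres. The forward reaction must add at the ipso–ortho bond away from the silyloxy group, discriminate the enantiofaces, and leave C5–H in place.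

**Diazoketone (8 ⇐ 5 + 6; 5 ⇐ 4 ⇐ 2 + 3; 2 ⇐ 1).** C4–C5 is cut to acid 5 and (trimethylsilyl)diazomethane 6. C2–C3 is cut by a Wittig reaction of aldehyde 2 with benzyl ylide 3 (ester 4), and 2 is the silyl ether of commercial 1. A malonic acid condensation is avoided: salicylaldehydes give coumarins, and hot amine would cleave the aryl silyl ether. The benzyl ester releases the acid in the hydrogenation that saturates the chain.

## Roads not taken

**Alternative 1:** The cut is C4–C5, with the cyclopentane closed last on an intact seven-membered dione.
- **Forward step:** a chiral triazolylidene carbene turns the aldehyde of 2-methyl-2-(3-oxopropyl)cycloheptane-1,3-dione A1 into an acyl anion equivalent that adds to one of the two enantiotopic ring ketones, giving cis-fused ketol A2.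
- **Merits:** the quaternary C1 is set directly and catalytically from an achiral trione made in two steps, without diazo compounds. On this point it is better than the chosen plan, which reaches C1 only by a relay (C5 to C4 to C1) that starts from a less predictable asymmetric carbene step.
- **Weak points:** A2 carries a hydroxyl at C5 on the face of the C1 methyl. The target needs hydrogen there on the opposite face, so a ring-fusion tertiary carbinol must be removed with net inversion, for which there is no dependable method. A2 also has no C8 methyl, no C8=C9 alkene and no C6 oxygen; C6 to C9 are four plain methylenes. The isopropyl addition must distinguish the C4 from the C10 ketone, and the benzoin is established mainly for five- and six-membered diones.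
- **Against it the chosen plan sets:** a skeleton that arrives with every substituent position already marked and with C5–H in place.

**Alternative 2:** The cut is C9–C10, with the cycloheptene closed last.
- **Forward step:** Z-alkenyl iodide/aldehyde A3 undergoes a Nozaki–Hiyama–Kishi reaction (CrCl2, catalytic NiCl2) to A4, which is identical with compound 19 of the chosen route.
- **Merits:** the closure tolerates the ester, tertiary alcohol and silyl ether, creates the C10 carbinol and C8=C9 in one late operation, and starts with the C6 ester already installed by acyclic chemistry. The end-game is more convincing than the chosen one, which reaches 19 only through an epoxidation, a hydrogenolysis and a reagent-controlled reduction whose facial outcomes are less certain.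
- **Weak points:** A3 is a cyclopentane with three contiguous stereocentres (including quaternary C1 bearing the formyl group), a fourth at C6 and a trisubstituted Z-iodoalkene. Its synthesis would be far longer than the five steps to trienone 10 and would carry the whole stereochemical burden. Closure onto a neopentyl aldehyde is slow, the C10 configuration under substrate control is unpredictable, and stoichiometric chromium is used late.
- **Against it the chosen plan sets:** both rings and the full carbon skeleton made in one catalytic step from a cheap arene.

**Alternative 3:** The cuts are C1–CH3 and C5–C6 on a cyclopentenone.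
- **Forward step:** copper-catalysed enantioselective transfer of methyl from Me3Al to the β-carbon of enone A5 gives an aluminium enolate that is trapped at C5 by aldehyde A6, giving aldol A7 with C1, C5 and C6 set.
- **Merits:** three stereocentres, including quaternary C1 and the C6 oxygen, come from one step and trivial materials. The C6 oxygen arrives with the C5–C6 bond instead of by a late epoxidation, which is a real advantage over the chosen plan.
- **Weak points:** β-substituted cyclopentenones are the least reactive and least selective substrates for this addition. The enolate faces at C5 differ only by CH3 against CH2OSi on C1, so the C1/C5 relationship is weakly controlled, and the aldol configuration at C6 with an aluminium enolate is not predictable. A6 is a β,γ-unsaturated aldehyde that conjugates easily. After the key step the seven-membered ring is still open, and closing C9–C10 with the alkene at C8=C9 needs further C–C chemistry close to that of Alternative 2.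
- **Against it the chosen plan sets:** ring construction finished at step 5 and a relay in which each later centre is tied to an earlier one.

Key step: step 5

## Remarks before the steps

- Locants C1–C10 (and C11 for the cyclopropane CH2) are the numbering of the first section, not azulene locants, unless an azulene name is given.
- The route is written for the enantiomer of the bis(oxazoline) ligand that gives (5R)-10.
- Assumption: 4-[(tert-butyldimethylsilyl)oxy]benzoic acid 17 and ylide 3 are catalogue compounds.

## Route

Step 1
Reactants: 1 2-hydroxy-4-methylbenzaldehyde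
Product: 2 2-[(tert-butyldimethylsilyl)oxy]-4-methylbenzaldehyde
Conditions: TBSCl, imidazole, DMF, rt
Reagents that add atoms: tert-butyldimethylsilyl chloride, CC(C)(C)[Si](C)(C)Cl
Why: Standard imidazole-promoted O-silylation of a phenol; the aryl silyl ether later becomes the silyl enol ether that allows a base-mediated cyclopropanol opening, which an aryl methyl ether would not.

Step 2
Reactants: 2 2-[(tert-butyldimethylsilyl)oxy]-4-methylbenzaldehyde; 3 benzyl (triphenylphosphoranylidene)acetate
Product: 4 benzyl (E)-3-{2-[(tert-butyldimethylsilyl)oxy]-4-methylphenyl}prop-2-enoate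
Conditions: toluene, 80 °C
Reagents that add atoms: none
Why: Wittig olefination with a stabilised ylide gives the (E)-cinnamate under neutral conditions that spare the aryl silyl ether; the alkene geometry is irrelevant because it is hydrogenated next.

Step 3
Reactants: 4 benzyl (E)-3-{2-[(tert-butyldimethylsilyl)oxy]-4-methylphenyl}prop-2-enoate
Product: 5 3-{2-[(tert-butyldimethylsilyl)oxy]-4-methylphenyl}propanoic acid
Conditions: H2 (1 atm), 10% Pd/C, EtOAc, rt
Reagents that add atoms: none
Why: Catalytic hydrogenation saturates the cinnamate alkene and hydrogenolyses the benzyl ester in one operation, giving the acid without a hydrolysis that could cleave the aryl silyl ether.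

Step 4
Reactants: 5 3-{2-[(tert-butyldimethylsilyl)oxy]-4-methylphenyl}propanoic acid; 6 (trimethylsilyl)diazomethane
Product: 8 1-diazo-4-{2-[(tert-butyldimethylsilyl)oxy]-4-methylphenyl}butan-2-one, via mixed ethyl carbonic anhydride 7 (not isolated)
Conditions: ClCO2Et, Et3N, THF, −15 °C; then 6 (2 M in hexanes), MeCN, 0 °C to rt
Reagents that add atoms: ethyl chloroformate, CCOC(=O)Cl (its atoms stay only in intermediate 7)
Why: Acylation of (trimethylsilyl)diazomethane by a mixed carbonic anhydride (Arndt–Eistert-type diazoketone synthesis), with protodesilylation on work-up; the anhydride is preferred to the acid chloride so that no HCl is present to cause desilylative lactonisation to a dihydrocoumarin.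

Step 5
Reactants: 8 1-diazo-4-{2-[(tert-butyldimethylsilyl)oxy]-4-methylphenyl}butan-2-one
Product: 10 (8aR)-4-[(tert-butyldimethylsilyl)oxy]-6-methyl-3,8a-dihydroazulen-1(2H)-one [route numbering: (5R); ketone at C4, H at C5, silyl enol ether C1=C10, alkenes C6=C7 and C8=C9], via norcaradiene 9 (not isolated)
Conditions: [Cu(MeCN)4]PF6 (5 mol %), 2,2′-(propane-2,2-diyl)bis(4-tert-butyl-4,5-dihydro-1,3-oxazole) (tBu-box, 6 mol %, used as whichever enantiomer delivers (5R)-10), Na[B(3,5-(CF3)2C6H3)4] (6 mol %), CH2Cl2, 40 °C, slow addition of 8; filtration through deactivated neutral alumina, used at once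
Reagents that add atoms: none
Why: The copper–bis(oxazoline) complex (monovalent copper) converts 8 into an electrophilic copper carbene at C5 with loss of N2. The carbene adds across the arene bond C1–C6 (ipso–ortho, remote from the silyloxy group) to give norcaradiene 9, forming C5–C1 and C5–C6, and 9 opens by thermal 6π disrotatory electrocyclic cleavage of C1–C6 to cycloheptatriene 10. The closest known reaction type is the intramolecular Buchner reaction of 1-diazo-4-arylbutan-2-ones, including its enantioselective copper–bis(oxazoline) variants. The cyclopentanone closes in a 5-exo sense as the tether C2–C3–C4 delivers C5 to C1 during the [2+1] cycloaddition; the seven-membered ring is not closed end to end but arises by one-carbon expansion of the benzene ring. C5 is the only new stereocentre and is fixed by the enantioface of the arene bond that the C2-symmetric ligand exposes to the carbene; the electrocyclic opening does not touch it. The step needs addition at C1–C6 and not C1–C10, which the substrate secures because C1–C10 is fully substituted and shielded by the bulky silyloxy group and because a cyclopropane formed there would be a donor–acceptor cyclopropane that reverts. It also needs the doubly allylic, carbonyl-activated C5–H to survive, so the reaction is run at or below 40 °C without amine base and 10 is carried on without storage.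

Step 6
Reactants: 10 (8aR)-4-[(tert-butyldimethylsilyl)oxy]-6-methyl-3,8a-dihydroazulen-1(2H)-one
Product: 11 (4R,5R)-tertiary alcohol: the C4 ketone of 10 replaced by C(OH)(isopropyl), hydroxyl anti to H5, silyl trienol ether unchanged
Conditions: iPrMgCl, CeCl3 (dried), THF, −78 °C; crude 10 added cold
Reagents that add atoms: isopropylmagnesium chloride, CC(C)[Mg]Cl
Why: Organocerium 1,2-addition: the weakly basic isopropylcerium reagent adds to the easily enolised ketone without deprotonating C5 or transferring β-hydride. Attack comes on the carbonyl face syn to H5 and anti to the C5–C6 bond (steric approach control), which places the C4 hydroxyl anti to H5 and, by removing the carbonyl, makes C5 configurationally stable.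

Step 7
Reactants: 11 (4R,5R)-tertiary alcohol
Product: 12 (1R,4R,5R,10R)-siloxycyclopropane: the C1=C10 bond of 11 bridged by CH2 (C11) on the face of the C4 hydroxyl, silyloxy group on C10, diene C6=C7–C8(CH3)=C9 retained
Conditions: Et2Zn, CH2I2, CH2Cl2, −20 to 0 °C; NaHCO3 quench
Reagents that add atoms: diiodomethane, ICI
Why: Hydroxyl-directed Simmons–Smith cyclopropanation (Furukawa conditions): the zinc alkoxide of the homoallylic C4 hydroxyl delivers the carbenoid to the most electron-rich alkene, the silyl enol ether C1=C10, on the face of that hydroxyl. The new CH2 therefore lies anti to H5, which sets quaternary C1 with the trans ring-fusion relationship.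

Step 8
Reactants: 12 (1R,4R,5R,10R)-siloxycyclopropane
Product: 14 (1S,4R,5R)-4-hydroxy-4-isopropyl-1,8-dimethyl dienone: C10 ketone conjugated to C9=C8(CH3)–C7=C6, trans-fused, C1 methyl anti to H5, via cyclopropanol 13 (not isolated)
Conditions: TBAF, wet THF, 0 °C to rt; then K2CO3 (cat.), MeOH, rt
Reagents that add atoms: none
Why: Fluoride desilylation to cyclopropanol 13, then base-induced cyclopropanol ring opening (the second half of the cyclopropanation/ring-opening α-methylation of silyl enol ethers): the alkoxide cleaves the C10–CH2 bond towards the primary carbon, which is protonated to the C1 methyl while C10 becomes the dienone carbonyl. Base is used because acid would protonate the diene and expand the alkenylcyclopropanol to a cyclobutanone.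

Step 9
Reactants: 14 (1S,4R,5R)-dienone
Product: 15 (1S,4R,5S,6R,7S)-6,7-epoxy enone: epoxide oxygen on the face of H5, anti to the C1 methyl; enone C10(=O)–C9=C8 retained
Conditions: mCPBA, NaHCO3, CH2Cl2, 0 °C
Reagents that add atoms: 3-chloroperbenzoic acid, OOC(=O)c1cccc(Cl)c1
Why: Peracid epoxidation of a dienone takes the more electron-rich γ,δ-alkene C6=C7 and leaves the deactivated C8=C9. The axial C1 methyl, 1,3-related to C6, shields its own face, so oxygen is expected on the face of H5, which is the C6 configuration of the target.

Step 10
Reactants: 15 (1S,4R,5S,6R,7S)-6,7-epoxy enone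
Product: 16 (1S,4R,5S,6S)-4,6-dihydroxy-4-isopropyl-1,8-dimethyl enone: C6 hydroxyl syn to H5, C7 methylene, C8=C9–C10=O
Conditions: Pd2(dba)3·CHCl3 (cat.), n-Bu3P, HCO2H, Et3N, 1,4-dioxane, rt
Reagents that add atoms: none
Why: Palladium-catalysed formate hydrogenolysis of an alkenyl oxirane: zerovalent palladium opens the allylic C7–O bond to a π-allyl complex and the formate-derived hydride is delivered to C7, the terminus that keeps the enone conjugated. The C6–O bond is not touched, so the C6 configuration of the epoxide is retained.

Step 11
Reactants: 16 (1S,4R,5S,6S)-dihydroxy enone; 17 4-[(tert-butyldimethylsilyl)oxy]benzoic acid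
Product: 18 (1S,4R,5S,6S)-6-{4-[(tert-butyldimethylsilyl)oxy]benzoyloxy} enone
Conditions: EDC·HCl, DMAP (cat.), CH2Cl2, 0 °C to rt
Reagents that add atoms: none
Why: Steglich esterification acylates only the secondary C6 hydroxyl, the tertiary C4 hydroxyl being inert; doing this while C10 is a ketone avoids differentiating two secondary hydroxyls.

Step 12
Reactants: 18 (1S,4R,5S,6S)-6-aroyloxy enone
Product: 19 (1S,4R,5S,6S,10R)-allylic alcohol: C10 hydroxyl syn to H5 and anti to the C1 methyl
Conditions: (S)-2-methyl-CBS-oxazaborolidine, catecholborane, toluene, −78 to −40 °C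
Reagents that add atoms: none
Why: Corey–Bakshi–Shibata reduction gives 1,2-reduction under reagent control: with quaternary C1 as the large flank and the alkene CH (C9) as the small one, the (S)-catalyst is expected to deliver hydride on the face of the C1 methyl and give the (10R)-alcohol. Catalyst control is needed because no ring substituent is placed to direct hydride to that face.

Step 13
Reactants: 19 (1S,4R,5S,6S,10R)-allylic alcohol; 20 angelic acid [(Z)-2-methylbut-2-enoic acid]
Product: 22 (1S,4R,5S,6S,10R)-10-angeloyloxy-6-{4-[(tert-butyldimethylsilyl)oxy]benzoyloxy} compound, via angelic 2,4,6-trichlorobenzoic anhydride 21 (not isolated)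
Conditions: 20, 2,4,6-Cl3C6H2COCl, Et3N, toluene, rt; then 19, 80 °C (no DMAP)
Reagents that add atoms: 2,4,6-trichlorobenzoyl chloride, O=C(Cl)c1c(Cl)cc(Cl)cc1Cl (its atoms stay only in intermediate 21)
Why: Yamaguchi-type esterification through the preformed mixed anhydride, run without a nucleophilic catalyst, is the established way to acylate hindered alcohols with angelic acid without Z-to-E isomerisation; the shielded trichlorobenzoyl carbonyl sends the alcohol to the angeloyl carbonyl.

Step 14
Reactants: 22 (1S,4R,5S,6S,10R)-silyl-protected diester
Product: 23 CNP0273650.2, (1S,4R,5S,6S,10R)-10-angeloyloxy-4-hydroxy-6-(4-hydroxybenzoyloxy)-4-isopropyl-1,8-dimethyl trans-hydroazul-8-ene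
Conditions: TBAF, AcOH, THF, 0 °C
Reagents that add atoms: none
Why: Fluoride cleavage of the aryl silyl ether, buffered with acetic acid so that neither phenoxide nor fluoride attacks the esters or isomerises the angelate; the tertiary alcohol is untouched.

## Compound list

1 | 2-hydroxy-4-methylbenzaldehyde | Cc1ccc(C=O)c(O)c1 | starting material
2 | 2-[(tert-butyldimethylsilyl)oxy]-4-methylbenzaldehyde | Cc1ccc(C=O)c(O[Si](C)(C)C(C)(C)C)c1 | intermediate
3 | benzyl (triphenylphosphoranylidene)acetate | O=C(OCc1ccccc1)C=P(c1ccccc1)(c1ccccc1)c1ccccc1 | starting material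
4 | benzyl (E)-3-{2-[(tert-butyldimethylsilyl)oxy]-4-methylphenyl}prop-2-enoate | Cc1ccc(/C=C/C(=O)OCc2ccccc2)c(O[Si](C)(C)C(C)(C)C)c1 | intermediate
5 | 3-{2-[(tert-butyldimethylsilyl)oxy]-4-methylphenyl}propanoic acid | Cc1ccc(CCC(=O)O)c(O[Si](C)(C)C(C)(C)C)c1 | intermediate
6 | (trimethylsilyl)diazomethane | C[Si](C)(C)C=[N+]=[N-] | starting material
7 | ethyl carbonic 3-{2-[(tert-butyldimethylsilyl)oxy]-4-methylphenyl}propanoic anhydride | CCOC(=O)OC(=O)CCc1ccc(C)cc1O[Si](C)(C)C(C)(C)C | intermediate
8 | 1-diazo-4-{2-[(tert-butyldimethylsilyl)oxy]-4-methylphenyl}butan-2-one | CC(C)(C)[Si](C)(C)Oc1cc(C)ccc1CCC(=O)C=[N+]=[N-] | intermediate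
9 | norcaradiene valence tautomer of 10 (cyclopropane C1–C5–C6, diene C7=C8–C9=C10, same C5 configuration) | CC(C)(C)[Si](C)(C)OC1=CC(C)=C[C@@H]2[C@H]3C(=O)CC[C@@]123 | intermediate
10 | (8aR)-4-[(tert-butyldimethylsilyl)oxy]-6-methyl-3,8a-dihydroazulen-1(2H)-one | CC(C)(C)[Si](C)(C)OC1=C2CCC(=O)[C@@H]2C=CC(C)=C1 | intermediate
11 | (4R,5R)-10-[(tert-butyldimethylsilyl)oxy]-4-isopropyl-8-methyl bicyclic trien-4-ol (C1=C10, C6=C7, C8=C9; OH anti to H5) | CC(C)(C)[Si](C)(C)OC1=C2CC[C@@](O)(C(C)C)[C@@H]2C=CC(C)=C1 | intermediate
12 | (1R,4R,5R,10R)-siloxycyclopropane (C1–C11–C10 ring on the face of the C4 hydroxyl; diene C6=C7–C8=C9) | CC(C)(C)[Si](C)(C)O[C@@]12C[C@@]13CC[C@@](O)(C(C)C)[C@@H]3C=CC(C)=C2 | intermediate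
13 | (1R,4R,5R,10R)-cyclopropanol (12 without the silyl group) | O[C@@]12C[C@@]13CC[C@@](O)(C(C)C)[C@@H]3C=CC(C)=C2 | intermediate
14 | (1S,4R,5R)-4-hydroxy-4-isopropyl-1,8-dimethyl trans-fused dienone (C10=O, C8=C9, C6=C7) | O=C1C=C(C)C=C[C@@H]2[C@]1(C)CC[C@@]2(O)C(C)C | intermediate
15 | (1S,4R,5S,6R,7S)-6,7-epoxy-4-hydroxy-4-isopropyl-1,8-dimethyl enone (epoxide syn to H5) | O=C1C=C(C)[C@@H]3O[C@@H]3[C@@H]2[C@]1(C)CC[C@@]2(O)C(C)C | intermediate
16 | (1S,4R,5S,6S)-4,6-dihydroxy-4-isopropyl-1,8-dimethyl enone (C8=C9–C10=O) | O=C1C=C(C)C[C@H](O)[C@@H]2[C@]1(C)CC[C@@]2(O)C(C)C | intermediate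
17 | 4-[(tert-butyldimethylsilyl)oxy]benzoic acid | CC(C)(C)[Si](C)(C)Oc1ccc(C(=O)O)cc1 | starting material
18 | (1S,4R,5S,6S)-6-{4-[(tert-butyldimethylsilyl)oxy]benzoyloxy}-4-hydroxy-4-isopropyl-1,8-dimethyl enone | O=C1C=C(C)C[C@H](OC(=O)c3ccc(O[Si](C)(C)C(C)(C)C)cc3)[C@@H]2[C@]1(C)CC[C@@]2(O)C(C)C | intermediate
19 | (1S,4R,5S,6S,10R)-6-{4-[(tert-butyldimethylsilyl)oxy]benzoyloxy}-4,10-dihydroxy-4-isopropyl-1,8-dimethyl hydroazul-8-ene | O[C@@H]1C=C(C)C[C@H](OC(=O)c3ccc(O[Si](C)(C)C(C)(C)C)cc3)[C@@H]2[C@]1(C)CC[C@@]2(O)C(C)C | intermediate
20 | angelic acid, (Z)-2-methylbut-2-enoic acid | C/C=C(/C)C(=O)O | starting material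
21 | angelic 2,4,6-trichlorobenzoic anhydride | C/C=C(/C)C(=O)OC(=O)c1c(Cl)cc(Cl)cc1Cl | intermediate
22 | (1S,4R,5S,6S,10R)-10-angeloyloxy-6-{4-[(tert-butyldimethylsilyl)oxy]benzoyloxy}-4-hydroxy-4-isopropyl-1,8-dimethyl hydroazul-8-ene | C/C=C(/C)C(=O)O[C@@H]1C=C(C)C[C@H](OC(=O)c3ccc(O[Si](C)(C)C(C)(C)C)cc3)[C@@H]2[C@]1(C)CC[C@@]2(O)C(C)C | intermediate
23 | CNP0273650.2 | C/C=C(/C)C(=O)O[C@@H]1C=C(C)C[C@H](OC(=O)c2ccc(O)cc2)[C@@H]2[C@]1(C)CC[C@@]2(O)C(C)C | target

## Step count and least certain steps

Total step count: 14. Longest linear sequence: 14 steps (1 to 23); 3, 6, 17 and 20 are bought.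

**Step 5 (key step).** Three things may go wrong.
- Enantioface discrimination may be insufficient, because the tether carries no substituent to help the ligand.
- The C5 configuration may erode by enolisation, by a 1,5-hydrogen shift, or by isomerisation to the conjugated trienone.
- The carbene may be diverted to addition at the silyloxy-bearing bond, to desilylative spirocyclisation at C1, or to formal C–H insertion giving a 2-tetralone.

Fallback: enantiopurity is secured by diastereomer separation instead of by the catalyst. The cyclisation can then be run with whichever catalyst converts 8 most cleanly, including achiral dirhodium tetracarboxylates such as Rh2(O2CCF3)4 (divalent rhodium). The fallback sets out from 16 of insufficient enantiomeric purity. It is esterified at C6 with (1S)-camphanic chloride (pyridine, DMAP) to the camphanate of 16 F1 and the diastereomeric camphanate of ent-16 F2. F1 is separated by crystallisation or chromatography and cleaved (K2CO3, MeOH), which returns to the route at 16.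

**Step 7.** The zinc alkoxide is also homoallylic to C6=C7, so cyclopropanation may go there or occur twice. The tetrasubstituted enol ether may react slowly, and zinc iodide may rearrange the alkenyl siloxycyclopropane.
Fallback: replace cyclopropanation/opening by regiospecific enolate methylation. Setting out from 11, MeLi (2.2 equiv, THF, 0 °C to rt) cleaves the silyl enol ether to the dilithium enolate–alkoxide of 11 F3, which is C-methylated at C1 with MeI (THF/DMPU, −78 to 0 °C). Entry anti to the C4 isopropyl group is expected but less secure than directed delivery. This returns to the route at 14.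

**Step 9.** Facial selectivity may be poor: hydrogen-bond delivery by the C4 hydroxyl and the bulk of the isopropyl group both oppose the steric bias of the C1 methyl.
Fallback: make the face of epoxidation irrelevant and set C6 by intramolecular hydride delivery. Setting out from 14:
- the epoxide mixture (15 with its C6,C7-epimeric epoxide F4) is hydrogenolysed as in step 10 to 16 and the 6-epi alcohol F5;
- the mixture is oxidised (Dess–Martin periodinane, NaHCO3) to the single ene-dione F6;
- F6 is reduced at once with Me4NBH(OAc)3 in MeCN/AcOH at −20 °C (Evans–Saksena reduction). Hydride is delivered from boron bound to the C4 oxygen, giving the anti-1,3-diol with the C6 hydroxyl syn to H5.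

This returns at 16. The weak point is enolisation of F6 between its two carbonyls.

**Step 12.** The catalyst's preferred face may be opposed by the substrate, since hydride must enter next to the C1 methyl; reduction at the hindered carbonyl may be slow or partly conjugate.
Fallback: reduce under substrate control and invert while esterifying. Setting out from 18, NaBH4/CeCl3 (Luche reduction, MeOH, −78 °C) should give the 10-epi alcohol F7 (hydride anti to the methyl). Mitsunobu esterification of F7 with 20 (PPh3, DIAD, toluene, 0 °C) then inverts C10 and gives the angelate directly, returning at 22. Elimination or allylic transposition is the risk of that step.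

**Step 13.** Acylation of the neopentyl, allylic C10 hydroxyl may be incomplete, and forcing it risks isomerisation of the angelate to the tiglate.
Fallback: build the Z-alkene after the ester bond. Setting out from 19, esterification with 2-[bis(2,2,2-trifluoroethoxy)phosphoryl]propanoic acid (DCC, DMAP, which can be forced because no isomerisable alkene is present) gives the phosphonopropanoate of 19 F8. Still–Gennari olefination of F8 with acetaldehyde (KN(SiMe3)2, 18-crown-6, THF, −78 °C) gives the Z-configured angelate and returns at 22.

## Further compounds

F1 | step 5 | (1S)-camphanate of 16 at the C6 oxygen | O=C1C=C(C)C[C@H](OC(=O)[C@@]34CC[C@@](C)(C(=O)O3)C4(C)C)[C@@H]2[C@]1(C)CC[C@@]2(O)C(C)C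
F2 | step 5 | (1S)-camphanate of ent-16 (diastereomer removed) | O=C1C=C(C)C[C@@H](OC(=O)[C@@]34CC[C@@](C)(C(=O)O3)C4(C)C)[C@H]2[C@@]1(C)CC[C@]2(O)C(C)C
F3 | step 7 | dilithium enolate–alkoxide of 11 (enolate O on C10, alkoxide on C4) | [Li+].[Li+].[O-]C1=C2CC[C@@]([O-])(C(C)C)[C@@H]2C=CC(C)=C1
F4 | step 9 | (1S,4R,5S,6S,7R)-6,7-epoxy enone, epoxide anti to H5 (epimer of 15) | O=C1C=C(C)[C@H]3O[C@H]3[C@@H]2[C@]1(C)CC[C@@]2(O)C(C)C
F5 | step 9 | (1S,4R,5S,6R)-4,6-dihydroxy enone (6-epimer of 16) | O=C1C=C(C)C[C@@H](O)[C@@H]2[C@]1(C)CC[C@@]2(O)C(C)C
F6 | step 9 | (1S,4R,5R)-4-hydroxy-4-isopropyl-1,8-dimethyl-8-ene-6,10-dione | O=C1C=C(C)CC(=O)[C@@H]2[C@]1(C)CC[C@@]2(O)C(C)C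
F7 | step 12 | (1S,4R,5S,6S,10S)-allylic alcohol (10-epimer of 19) | O[C@H]1C=C(C)C[C@H](OC(=O)c3ccc(O[Si](C)(C)C(C)(C)C)cc3)[C@@H]2[C@]1(C)CC[C@@]2(O)C(C)C
F8 | step 13 | 2-[bis(2,2,2-trifluoroethoxy)phosphoryl]propanoate of 19 at the C10 oxygen (epimers at the phosphonate carbon) | CC(C(=O)O[C@@H]1C=C(C)C[C@H](OC(=O)c3ccc(O[Si](C)(C)C(C)(C)C)cc3)[C@@H]2[C@]1(C)CC[C@@]2(O)C(C)C)P(=O)(OCC(F)(F)F)OCC(F)(F)F
A1 | alternative 1 | 2-methyl-2-(3-oxopropyl)cycloheptane-1,3-dione | O=CCCC1(C)C(=O)CCCCC1=O
A2 | alternative 1 | cis-fused bicyclic ketol (C5 hydroxyl, C1 methyl, ketones at C4 and C10) | O=C1CCCC[C@@]2(O)[C@]1(C)CCC2=O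
A3 | alternative 2 | cyclopentane aldehyde carrying the C6 aroyloxy side chain with a (Z)-alkenyl iodide at C9 | I/C=C(C)\C[C@H](OC(=O)c1ccc(O[Si](C)(C)C(C)(C)C)cc1)[C@@H]1[C@@](C)(C=O)CC[C@@]1(O)C(C)C
A4 | alternative 2 | 10-hydroxy hydroazulene aroyl ester, O-silyl phenol (identical with 19) | O[C@@H]1C=C(C)C[C@H](OC(=O)c3ccc(O[Si](C)(C)C(C)(C)C)cc3)[C@@H]2[C@]1(C)CC[C@@]2(O)C(C)C
A5 | alternative 3 | 3-{[(tert-butyldimethylsilyl)oxy]methyl}cyclopent-2-en-1-one | O=C1CCC(CO[Si](C)(C)C(C)(C)C)=C1
A6 | alternative 3 | 3-methylbut-3-enal | C=C(C)CC=O
A7 | alternative 3 | trisubstituted cyclopentanone aldol with C1, C5 and C6 set | C=C(C)C[C@H](O)[C@@H]1[C@](CO[Si](C)(C)C(C)(C)C)(C)CCC1=O
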